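The route cuts the biaryl bond between rings B and C (rings A and D are the terminal rings; ring B carries the lone C–H and is bonded to A; ring C carries Br and is bonded to D). It exploits two symmetries: the A–B half is a hexaoxygenated biphenyl with four equivalent C–H positions, and in ring C the carbon bonded to ring B and the carbon carrying Br are mirror images across the C2···C5 line. One operation therefore metalates 2,2',4,4',6,6'-hexamethoxybiphenyl at C–H (Li, then Zn) and Negishi-couples it once with its symmetric 3,5-dibromo analogue; the untouched C–Br is the bromine of the target. BBr3 then frees twelve phenols.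

Key step: step 4

Assumption: the target SMILES defines no stereochemical element; the axis between rings B and C, the only one flanked by two rings that are unsymmetrical about it, is left uncontrolled and the compound is made as the mixture of its two axial forms.

Step 1
Reactants: 1 (2,4,6-trimethoxyphenyl)boronic acid; 2 2-bromo-1,3,5-trimethoxybenzene
Product: 3 2,2',4,4',6,6'-hexamethoxy-1,1'-biphenyl
Conditions: 1 (1.5 equiv), 2 (1.0 equiv), Pd(OAc)2 (2 mol %), SPhos (4 mol %), K3PO4 (3 equiv), toluene/H2O, 100 °C, argon
Reagents that add atoms: none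
Why: Suzuki–Miyaura coupling under SPhos-ligated palladium, an established catalyst type for tetra-ortho-substituted biaryls from 2,6-dialkoxyarylboronic acids, should join the two rings, the excess of 1 offsetting its protodeboronation.

Step 2
Reactants: 4 1,3,5-trimethoxybenzene
Product: 5 1,3,5-tribromo-2,4,6-trimethoxybenzene
Conditions: Br2 (3.3 equiv), CH2Cl2, 0 °C to rt
Reagents that add atoms: bromine, BrBr
Why: Exhaustive electrophilic aromatic bromination should be fast, since every ring C–H is ortho or para to three methoxy groups.

Step 3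
Reactants: 4 1,3,5-trimethoxybenzene; 5 1,3,5-tribromo-2,4,6-trimethoxybenzene
Product: 8 3,5-dibromo-2,2',4,4',6,6'-hexamethoxy-1,1'-biphenyl, via 2,4,6-trimethoxyphenyllithium 6 (not isolated), via (2,4,6-trimethoxyphenyl)zinc chloride 7 (not isolated)
Conditions: 4 (1.2 equiv), n-BuLi (1.0 equiv), THF, 0 °C to rt; ZnCl2 (1.1 equiv), 0 °C to rt; then 5 (3 equiv), Pd2(dba)3 (2 mol %), RuPhos (8 mol %), THF/NMP, 70 °C
Reagents that add atoms: none
Why: Directed ortho-lithiation of 4 between two methoxy groups and transmetalation give arylzinc 7, whose Negishi coupling at one of the three equivalent C–Br bonds of 5 should stop at mono-arylation because 5 is in large excess (recovered), RuPhos-ligated palladium being an established catalyst type for tetra-ortho-substituted biaryls.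

Step 4
Reactants: 3 2,2',4,4',6,6'-hexamethoxy-1,1'-biphenyl; 8 3,5-dibromo-2,2',4,4',6,6'-hexamethoxy-1,1'-biphenyl
Product: 11 5''-bromo-2,2',2'',2''',4,4',4'',4''',6,6',6'',6'''-dodecamethoxy-1,1':3',1'':3'',1'''-quaterphenyl, via (2,2',4,4',6,6'-hexamethoxybiphenyl-3-yl)lithium 9 (not isolated), via (2,2',4,4',6,6'-hexamethoxybiphenyl-3-yl)zinc chloride 10 (not isolated)
Conditions: 3 (1.5 equiv), n-BuLi (1.0 equiv), THF, 0 °C to rt; ZnCl2 (1.1 equiv), 0 °C to rt; then 8 (2.5 equiv), Pd2(dba)3 (2.5 mol %), RuPhos (10 mol %), THF/NMP, 70 °C
Reagents that add atoms: none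
Why: n-BuLi removes one of the four symmetry-equivalent ring protons of 3 (each lies between two methoxy groups, directed ortho-metalation), ZnCl2 turns aryllithium 9 into arylzinc 10, and RuPhos-ligated zerovalent palladium inserts into one of the two homotopic C–Br bonds of 8, transmetalates with 10 and reductively eliminates the ring B–ring C bond. The closest known reaction type is the Negishi coupling of 2,6-dialkoxyarylzinc halides with di-ortho-substituted aryl bromides under dialkylbiarylphosphine ligands, which is established for tetra-ortho-substituted biaryls. No ring is closed and no stereocentre is set; the new axis forms without control, as the assumption allows. The step needs mono-metalation of 3 and mono-arylation of 8, so 3 is kept in excess over n-BuLi (which also leaves no n-BuLi to form butylzinc species) and 8 in excess over 10, and both are recovered. Regiochemistry cannot go wrong, because every C–H of 3 and both C–Br bonds of 8 are equivalent, and the C–Br bond that is left is the bromine of the target.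

Step 5
Reactants: 11 5''-bromo-2,2',2'',2''',4,4',4'',4''',6,6',6'',6'''-dodecamethoxy-1,1':3',1'':3'',1'''-quaterphenyl
Product: 12 5''-bromo-1,1':3',1'':3'',1'''-quaterphenyl-2,2',2'',2''',4,4',4'',4''',6,6',6'',6'''-dodecol (CNP0203036.0)
Conditions: BBr3 (30 equiv), CH2Cl2, −78 °C to rt, argon; then MeOH, H2O, 0 °C
Reagents that add atoms: none
Why: Lewis acid-mediated cleavage of aryl methyl ethers (boron binds each oxygen and bromide attacks the methyl group by SN2) should free all twelve phenols on aqueous work-up, the aryl bromide and the biaryl bonds being inert to BBr3.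

Compound list
1 | (2,4,6-trimethoxyphenyl)boronic acid | COc1cc(OC)c(B(O)O)c(OC)c1 | starting material
2 | 2-bromo-1,3,5-trimethoxybenzene | COc1cc(OC)c(Br)c(OC)c1 | starting material
3 | 2,2',4,4',6,6'-hexamethoxy-1,1'-biphenyl | COc1cc(OC)c(-c2c(OC)cc(OC)cc2OC)c(OC)c1 | intermediate
4 | 1,3,5-trimethoxybenzene | COc1cc(OC)cc(OC)c1 | starting material
5 | 1,3,5-tribromo-2,4,6-trimethoxybenzene | COc1c(Br)c(OC)c(Br)c(OC)c1Br | intermediate
6 | 2,4,6-trimethoxyphenyllithium | [Li]c1c(OC)cc(OC)cc1OC | intermediate
7 | (2,4,6-trimethoxyphenyl)zinc chloride | Cl[Zn]c1c(OC)cc(OC)cc1OC | intermediate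
8 | 3,5-dibromo-2,2',4,4',6,6'-hexamethoxy-1,1'-biphenyl | COc1cc(OC)c(-c2c(OC)c(Br)c(OC)c(Br)c2OC)c(OC)c1 | intermediate
9 | (2,2',4,4',6,6'-hexamethoxybiphenyl-3-yl)lithium | [Li]c1c(OC)cc(OC)c(-c2c(OC)cc(OC)cc2OC)c1OC | intermediate
10 | (2,2',4,4',6,6'-hexamethoxybiphenyl-3-yl)zinc chloride | Cl[Zn]c1c(OC)cc(OC)c(-c2c(OC)cc(OC)cc2OC)c1OC | intermediate
11 | 5''-bromo-2,2',2'',2''',4,4',4'',4''',6,6',6'',6'''-dodecamethoxy-1,1':3',1'':3'',1'''-quaterphenyl (dodecamethyl ether of the target) | COc1cc(OC)c(-c2c(OC)cc(OC)c(-c3c(OC)c(Br)c(OC)c(-c4c(OC)cc(OC)cc4OC)c3OC)c2OC)c(OC)c1 | intermediate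
12 | 5''-bromo-1,1':3',1'':3'',1'''-quaterphenyl-2,2',2'',2''',4,4',4'',4''',6,6',6'',6'''-dodecol (CNP0203036.0) | Oc1cc(O)c(-c2c(O)cc(O)c(-c3c(O)c(Br)c(O)c(-c4c(O)cc(O)cc4O)c3O)c2O)c(O)c1 | target

Total step count: 5. Longest linear sequence: 4 steps (steps 2, 3, 4 and 5; step 1 is the side branch that supplies 3).

Steps most likely to fail

Step 4 (key step). The coupling may stall at transmetalation or reductive elimination because four methoxy groups crowd the new axis, so that protodemetalation of 10 and hydrodebromination of 8 take over. Double metalation of 3 or a second arylation of 8 may also spread the material over higher oligomers. The fallback reverses the roles and defines both partners before the coupling. Setting out from 3, NIS (1 equiv, MeCN, catalytic TFA, 0 °C) should give 3-iodo-2,2',4,4',6,6'-hexamethoxy-1,1'-biphenyl F1, which is purified from any di-iodide. Setting out from 8, a single bromine–lithium exchange (n-BuLi, 1.0 equiv, THF, −78 °C) should give (5-bromo-2,2',4,4',6,6'-hexamethoxybiphenyl-3-yl)lithium F2. This desymmetrization is not statistical, since a second exchange on the already anionic ring is disfavoured. ZnCl2 converts F2 into (5-bromo-2,2',4,4',6,6'-hexamethoxybiphenyl-3-yl)zinc chloride F3. Negishi coupling of F3 with F1 (Pd2(dba)3, RuPhos, THF, 40 °C) takes place at the C–I bond, which zerovalent palladium enters far faster than the hindered C–Br bond, and returns to the route at 11.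

Step 3. The arylation may run on to the bis- and tris-arylated products once the first aryl group is in place, because the remaining C–Br bonds are barely less reactive, and the mixture may be hard to separate. The fallback differentiates the halogens instead of relying on excess. Setting out from 4, NBS (2 equiv, MeCN, 0 °C) should give 1,3-dibromo-2,4,6-trimethoxybenzene F4. NIS with catalytic TFA in MeCN then iodinates the last C–H to give 1,3-dibromo-5-iodo-2,4,6-trimethoxybenzene F5. Negishi coupling of arylzinc 7 (made from 4 as in step 3) with F5 at rt to 40 °C (Pd2(dba)3, RuPhos, THF) should take place only at the C–I bond and returns to the route at 8.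

Step 5. Cleavage of twelve ethers may stop short of completion, and the free dodecaphenol may suffer air oxidation or acid-promoted loss of the ring C bromine while it is handled in aqueous acid. The fallback isolates the product through a stable derivative. Setting out from 11, the BBr3 treatment is run as in step 5 and the crude product is acetylated at once (Ac2O, pyridine, DMAP, rt) to the dodecaacetate of the target F6. F6 can be chromatographed, and partly methylated material is separated at this stage and resubmitted. Transesterification of pure F6 in degassed MeOH with catalytic HCl (from AcCl) at rt under argon returns to the route at 12 with only volatile by-products.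

Further compounds
F1 | step 4 | 3-iodo-2,2',4,4',6,6'-hexamethoxy-1,1'-biphenyl | COc1cc(OC)c(-c2c(OC)cc(OC)c(I)c2OC)c(OC)c1
F2 | step 4 | (5-bromo-2,2',4,4',6,6'-hexamethoxybiphenyl-3-yl)lithium | [Li]c1c(OC)c(Br)c(OC)c(-c2c(OC)cc(OC)cc2OC)c1OC
F3 | step 4 | (5-bromo-2,2',4,4',6,6'-hexamethoxybiphenyl-3-yl)zinc chloride | Cl[Zn]c1c(OC)c(Br)c(OC)c(-c2c(OC)cc(OC)cc2OC)c1OC
F4 | step 3 | 1,3-dibromo-2,4,6-trimethoxybenzene | COc1cc(OC)c(Br)c(OC)c1Br
F5 | step 3 | 1,3-dibromo-5-iodo-2,4,6-trimethoxybenzene | COc1c(Br)c(OC)c(I)c(OC)c1Br
F6 | step 5 | 5''-bromo-1,1':3',1'':3'',1'''-quaterphenyl-2,2',2'',2''',4,4',4'',4''',6,6',6'',6'''-dodecayl dodecaacetate | CC(=O)Oc1cc(OC(C)=O)c(-c2c(OC(C)=O)cc(OC(C)=O)c(-c3c(OC(C)=O)c(Br)c(OC(C)=O)c(-c4c(OC(C)=O)cc(OC(C)=O)cc4OC(C)=O)c3OC(C)=O)c2OC(C)=O)c(OC(C)=O)c1
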